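## Retrosynthetic overview

1. The target is methyl 7β-acetoxy-15-hydroxylabda-8(17),13E-dien-19-oate. The 7β-acetate comes from Mitsunobu inversion of a 7α-allylic alcohol made by SeO2 oxidation next to the C8=C17 methylene. The E-C13=C14/C15-OH unit comes from zirconium-catalysed methylalumination and hydroxymethylation of a terminal C13≡C14 alkyne.
2. The C3 methylene and the methyl ester are corrected after the key step: LiAlH4 removes the chiral ester and reduces the C3 ketone, the 3,19-cyclic thionocarbonate is cleaved at C3, and C19 is re-oxidised and methylated.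
3. Key disconnection: C4–C5 (ring A) and C9–C10 (ring B) are cut together, back to an acyclic (6E,10E)-dienynyl 2-methyl-3-oxo ester. In the forward sense one oxidative radical cascade closes ring A first, then ring B, and ends in the C8=C17 methylene.
4. Enabling feature: C4 carries the C18 methyl and the C19 carboxyl carbon and is bonded to C3, so with C3 as a ketone C4 is the radical carbon of a 2-methyl β-keto ester. C5=C10 and C8=C9 are the E-trisubstituted alkenes of a head-to-tail isoprenoid chain, spaced so that rings A and B each close 6-endo to a trans-decalin; the C17 methyl on C8 supplies the hydrogen lost in the termination.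
5. The chain is assembled from geranyl bromide, 1-(trimethylsilyl)propyne and 2-methylacetoacetate; (−)-8-phenylmenthol as the ester group sets the absolute configuration in the cascade.

Key step: step 6

Numbering: labdane numbering is used from step 6 on (ring A = C1–C5, C10; ring B = C5–C10; C17 = methylene carbon on C8; C18 = methyl on C4; C19 = carboxyl carbon on C4; C20 = methyl on C10; α = the face opposite to the C10 methyl).

Assumption: (−)-8-phenylmenthol, (1R,2S,5R), is taken as the enantiomer whose ester leaves open the face of the C4 radical 12 that leads to the 5α-H/10β-methyl series, by analogy with the sense of induction of 8-phenylmenthyl β-keto esters in related trivalent-manganese cyclizations; if a test cyclization showed the opposite sense, the (+)-enantiomer would be used with no other change.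

## Route

Step 1
Reactants: 1 (−)-8-phenylmenthol; 2 ethyl 2-methylacetoacetate
Product: 3 (−)-8-phenylmenthyl 2-methyl-3-oxobutanoate (C2 epimers)
Conditions: DMAP (cat.), toluene, reflux, EtOH distilled off
Reagents that add atoms: none
Why: DMAP-catalysed transesterification of a β-keto ester, which proceeds through the acylketene and therefore works with a hindered secondary alcohol; the C2 centre is left epimeric because it becomes a planar radical later.

Step 2
Reactants: 4 geranyl bromide; 5 1-(trimethylsilyl)propyne
Product: 7 trimethyl[(5E)-6,10-dimethylundeca-5,9-dien-1-yn-1-yl]silane, via 3-(trimethylsilyl)prop-2-ynyllithium 6 (not isolated)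
Conditions: 5, n-BuLi, THF, −78 °C; then 4, −78 °C to rt
Reagents that add atoms: none
Why: propargylic lithiation followed by SN2 alkylation at the primary allylic bromide, the silyl group keeping the anion propargylic and the E-alkene of the geranyl unit untouched.

Step 3
Reactants: 7 trimethyl[(5E)-6,10-dimethylundeca-5,9-dien-1-yn-1-yl]silane
Product: 8 (2E,6E)-2,6-dimethyl-11-(trimethylsilyl)undeca-2,6-dien-10-yn-1-ol
Conditions: SeO2 (cat.), t-BuOOH, salicylic acid (cat.), CH2Cl2, 0 °C to rt
Reagents that add atoms: tert-butyl hydroperoxide, CC(C)(C)OO (oxygen atom, transferred through catalytic SeO2, O=[Se]=O)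
Why: Riley-type allylic oxidation (ene reaction, then [2,3]-shift) should attack the E-methyl of the terminal isopropylidene, the most reactive alkene as in farnesyl derivatives, and give the E-allylic alcohol.

Step 4
Reactants: 8 (2E,6E)-2,6-dimethyl-11-(trimethylsilyl)undeca-2,6-dien-10-yn-1-ol
Product: 9 [(5E,9E)-11-bromo-6,10-dimethylundeca-5,9-dien-1-yn-1-yl]trimethylsilane
Conditions: CBr4, PPh3, CH2Cl2, 0 °C
Reagents that add atoms: carbon tetrabromide, BrC(Br)(Br)Br
Why: Appel reaction converts the primary allylic alcohol into the bromide under neutral conditions without allylic transposition or loss of alkene geometry.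

Step 5
Reactants: 3 (−)-8-phenylmenthyl 2-methyl-3-oxobutanoate; 9 [(5E,9E)-11-bromo-6,10-dimethylundeca-5,9-dien-1-yn-1-yl]trimethylsilane
Product: 11 (−)-8-phenylmenthyl (6E,10E)-2,6,10-trimethyl-3-oxo-15-(trimethylsilyl)pentadeca-6,10-dien-14-ynoate (C2 epimers), via sodium lithium dienolate 10 (not isolated)
Conditions: 3, NaH, THF, 0 °C; n-BuLi, 0 °C; then 9, 0 °C to rt; aq. NH4Cl
Reagents that add atoms: none
Why: dianion γ-alkylation of a β-keto ester, in which the more reactive terminal carbanion (the former acetyl methyl) displaces the allylic bromide in SN2 fashion and both E-alkenes are carried through unchanged.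

Step 6
Reactants: 11 (−)-8-phenylmenthyl (6E,10E)-2,6,10-trimethyl-3-oxo-15-(trimethylsilyl)pentadeca-6,10-dien-14-ynoate
Product: 15 (−)-8-phenylmenthyl 3-oxo-14-(trimethylsilyl)-15,16-dinorlabd-8(17)-en-13-yn-19-oate (5α-H; 10β-methyl; 4β-ester; 9β side chain), via C4 radical 12 (not isolated), via monocyclic C10 radical 13 (not isolated), via bicyclic C8 radical 14 (not isolated)
Conditions: Mn(OAc)3·2H2O (2.2 equiv), Cu(OAc)2·H2O (1 equiv), degassed AcOH, 25–40 °C
Reagents that add atoms: none
Why: Trivalent manganese oxidises the enol of the 2-methyl β-keto ester to the electrophilic C4 radical 12, which adds 6-endo-trig to C5 of the E-trisubstituted C5=C10 alkene (ring A, C4–C5 bond) to give the tertiary C10 radical 13; this adds 6-endo-trig to C9 of the C8=C9 alkene (ring B, C9–C10 bond) to give the tertiary C8 radical 14, which divalent copper oxidises through an alkylcopper species that loses a β-hydrogen from the C17 methyl to give the exocyclic methylene. The closest known reaction type is the Mn(OAc)3/Cu(OAc)2 oxidative free-radical polyene cyclization of 2-methyl-3-oxo polyenoates to trans-fused 4-carboalkoxy-4-methyl-3-decalones with an exocyclic alkene, including its 8-phenylmenthyl ester variant. C4 is set by the radical geometry, in which the ester lies anti to the ring ketone oxygen and therefore ends axial (β, C19) with the methyl equatorial; C5 and C10 follow from the chair transition states of the E-alkene (trans ring fusion), and C9 from the E-geometry of C8=C9, which places the side chain equatorial. The absolute sense should come from the auxiliary, whose phenyl ring stacks over one face of the planar C4 radical so that C5 bonds to the open face. The step needs 6-endo over 5-exo closure, secured by the methyl groups on C10 and C8 that direct attack to the less substituted alkene carbons, and oxidation of radical 14 faster than its 5-exo-dig attack on the side-chain alkyne, secured by stoichiometric Cu(OAc)2 and the bulky silyl group on the alkyne.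

Step 7
Reactants: 15 (−)-8-phenylmenthyl 3-oxo-14-(trimethylsilyl)-15,16-dinorlabd-8(17)-en-13-yn-19-oate
Product: 16 14-(trimethylsilyl)-15,16-dinorlabd-8(17)-en-13-yne-3β,19-diol
Conditions: LiAlH4, THF, 0 °C to reflux; aqueous NaOH work-up
Reagents that add atoms: none
Why: hydride reduction, in which the C3 ketone is attacked axially from the α face (the β face carries the axial C4 ester and the C10 methyl) to give the equatorial 3β-alcohol, the hindered ester is reduced to the C19 primary alcohol, and auxiliary 1 is returned for re-use.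

Step 8
Reactants: 16 14-(trimethylsilyl)-15,16-dinorlabd-8(17)-en-13-yne-3β,19-diol
Product: 17 cyclic 3β,19-thionocarbonate of 14-(trimethylsilyl)-15,16-dinorlabd-8(17)-en-13-yne-3β,19-diol
Conditions: 1,1'-thiocarbonyldiimidazole, DMAP (cat.), toluene, 100 °C
Reagents that add atoms: 1,1'-thiocarbonyldiimidazole, S=C(n1ccnc1)n1ccnc1
Why: thiocarbonylation of a 1,3-diol, feasible because the equatorial 3β-oxygen and the axial C19 oxygen are gauche and close a six-membered ring.

Step 9
Reactants: 17 cyclic 3β,19-thionocarbonate of 14-(trimethylsilyl)-15,16-dinorlabd-8(17)-en-13-yne-3β,19-diol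
Product: 19 15,16-dinorlabd-8(17)-en-13-yn-19-ol, via stannyl thiolcarbonate 18 (not isolated)
Conditions: Bu3SnH, AIBN (cat.), toluene, 110 °C; then NaOH, MeOH–THF, rt
Reagents that add atoms: none
Why: Barton–McCombie-type deoxygenation of a cyclic thionocarbonate, in which the tin adduct radical should fragment toward the secondary C3 radical and not the primary neopentyl C19 radical, hydrogen transfer gives the C3 methylene, and the basic methanolysis frees the C19 alcohol and removes the alkynyl silyl group.

Step 10
Reactants: 19 15,16-dinorlabd-8(17)-en-13-yn-19-ol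
Product: 20 15,16-dinorlabd-8(17)-en-13-yn-19-oic acid
Conditions: CrO3, H2SO4, acetone, 0 °C
Reagents that add atoms: chromium trioxide, O=[Cr](=O)=O; water, O (second carboxyl oxygen, through the aldehyde hydrate)
Why: Jones oxidation takes the neopentyl primary alcohol through the aldehyde hydrate to the acid, as is usual for axial 19-hydroxy groups of this skeleton, and the isolated methylene and alkyne tolerate the short exposure at 0 °C.

Step 11
Reactants: 20 15,16-dinorlabd-8(17)-en-13-yn-19-oic acid
Product: 21 methyl 15,16-dinorlabd-8(17)-en-13-yn-19-oate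
Conditions: trimethylsilyldiazomethane, MeOH–toluene, rt
Reagents that add atoms: trimethylsilyldiazomethane, C[Si](C)(C)C=[N+]=[N-] (methyl carbon)
Why: O-methylation of the carboxylic acid by diazomethane transfer, which needs no attack at the hindered axial carbonyl carbon.

Step 12
Reactants: 21 methyl 15,16-dinorlabd-8(17)-en-13-yn-19-oate
Product: 22 methyl 7α-hydroxy-15,16-dinorlabd-8(17)-en-13-yn-19-oate
Conditions: SeO2 (cat.), t-BuOOH, CH2Cl2, rt
Reagents that add atoms: tert-butyl hydroperoxide, CC(C)(C)OO (oxygen atom, transferred through catalytic SeO2, O=[Se]=O)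
Why: Riley-type allylic oxidation of the exocyclic methylene, in which the ene step removes the axial 7α-hydrogen (a methylene reacts before the C9 methine next to quaternary C10) and the [2,3]-shift returns oxygen to C7 on the α face, so the axial 7α-alcohol with C8=C17 restored is expected.

Step 13
Reactants: 22 methyl 7α-hydroxy-15,16-dinorlabd-8(17)-en-13-yn-19-oate
Product: 24 methyl 7α,15-dihydroxylabda-8(17),13E-dien-19-oate, via alkenylalane 23 (not isolated)
Conditions: AlMe3 (4 equiv), Cp2ZrCl2 (0.3 equiv), CH2Cl2, 0 °C to rt; volatiles removed; n-BuLi, THF, −78 °C; (CH2O)n, −78 °C to rt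
Reagents that add atoms: trimethylaluminium, C[Al](C)C (C16 methyl); paraformaldehyde, as formaldehyde C=O (C15 and its oxygen)
Why: Negishi zirconium-catalysed methylalumination adds methyl and aluminium syn across the terminal alkyne with aluminium on the terminal carbon, so hydroxymethylation of the derived alanate gives the E-trisubstituted allylic alcohol, while the C7 hydroxyl is carried as its aluminium alkoxide and the hindered ester is not attacked.

Step 14
Reactants: 24 methyl 7α,15-dihydroxylabda-8(17),13E-dien-19-oate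
Product: 25 methyl 15-(tert-butyldimethylsilyloxy)-7α-hydroxylabda-8(17),13E-dien-19-oate
Conditions: TBSCl, imidazole, CH2Cl2, 0 °C
Reagents that add atoms: tert-butyldimethylsilyl chloride, CC(C)(C)[Si](C)(C)Cl
Why: silylation selects the unhindered primary allylic alcohol over the axial secondary allylic alcohol at C7.

Step 15
Reactants: 25 methyl 15-(tert-butyldimethylsilyloxy)-7α-hydroxylabda-8(17),13E-dien-19-oate
Product: 26 methyl 7β-acetoxy-15-(tert-butyldimethylsilyloxy)labda-8(17),13E-dien-19-oate
Conditions: PPh3, DIAD, AcOH, THF, 0 °C to rt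
Reagents that add atoms: acetic acid, CC(=O)O
Why: Mitsunobu esterification, in which acetate displaces the activated axial 7α-oxyphosphonium group from the equatorial direction and inverts C7 to the equatorial 7β-acetate.

Step 16
Reactants: 26 methyl 7β-acetoxy-15-(tert-butyldimethylsilyloxy)labda-8(17),13E-dien-19-oate
Product: 27 methyl 7β-acetoxy-15-hydroxylabda-8(17),13E-dien-19-oate (target)
Conditions: HF·pyridine, pyridine–THF, 0 °C
Reagents that add atoms: none
Why: fluoride-mediated cleavage of the primary silyl ether, which leaves the allylic acetate and the methyl ester untouched.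

## Compound list

1 | (−)-8-phenylmenthol, (1R,2S,5R)-5-methyl-2-(2-phenylpropan-2-yl)cyclohexan-1-ol | O[C@@H]1C[C@H](C)CC[C@H]1C(C)(C)c1ccccc1 | starting material
2 | ethyl 2-methylacetoacetate (racemic) | CCOC(=O)C(C)C(C)=O | starting material
3 | (−)-8-phenylmenthyl 2-methyl-3-oxobutanoate (C2 epimers) | CC(=O)C(C)C(=O)O[C@@H]1C[C@H](C)CC[C@H]1C(C)(C)c1ccccc1 | intermediate
4 | geranyl bromide, (2E)-1-bromo-3,7-dimethylocta-2,6-diene | CC(C)=CCC/C(C)=C/CBr | starting material
5 | 1-(trimethylsilyl)propyne | CC#C[Si](C)(C)C | starting material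
6 | 3-(trimethylsilyl)prop-2-ynyllithium | [Li]CC#C[Si](C)(C)C | intermediate (not isolated)
7 | trimethyl[(5E)-6,10-dimethylundeca-5,9-dien-1-yn-1-yl]silane | CC(C)=CCC/C(C)=C/CCC#C[Si](C)(C)C | intermediate
8 | (2E,6E)-2,6-dimethyl-11-(trimethylsilyl)undeca-2,6-dien-10-yn-1-ol | OC/C(C)=C/CC/C(C)=C/CCC#C[Si](C)(C)C | intermediate
9 | [(5E,9E)-11-bromo-6,10-dimethylundeca-5,9-dien-1-yn-1-yl]trimethylsilane | BrC/C(C)=C/CC/C(C)=C/CCC#C[Si](C)(C)C | intermediate
10 | sodium lithium dienolate (dianion) of 3 | [Na+].[Li+].C=C([O-])C(C)=C([O-])O[C@@H]1C[C@H](C)CC[C@H]1C(C)(C)c1ccccc1 | intermediate (not isolated)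
11 | (−)-8-phenylmenthyl (6E,10E)-2,6,10-trimethyl-3-oxo-15-(trimethylsilyl)pentadeca-6,10-dien-14-ynoate (C2 epimers) | CC(C(=O)O[C@@H]1C[C@H](C)CC[C@H]1C(C)(C)c1ccccc1)C(=O)CC/C(C)=C/CC/C(C)=C/CCC#C[Si](C)(C)C | intermediate
12 | C4 radical of 11 (radical at the carbon between ketone and ester) | C[C](C(=O)O[C@@H]1C[C@H](C)CC[C@H]1C(C)(C)c1ccccc1)C(=O)CC/C(C)=C/CC/C(C)=C/CCC#C[Si](C)(C)C | intermediate (not isolated)
13 | monocyclic tertiary C10 radical (ring A closed; C4 and C5 set) | C[Si](C)(C)C#CCC/C=C(\C)CC[C@@H]1[C](C)CCC(=O)[C@]1(C)C(=O)O[C@@H]1C[C@H](C)CC[C@H]1C(C)(C)c1ccccc1 | intermediate (not isolated)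
14 | bicyclic tertiary C8 radical (rings A and B closed) | C[C]1CC[C@@H]2[C@](C)(CCC(=O)[C@]2(C)C(=O)O[C@@H]3C[C@H](C)CC[C@H]3C(C)(C)c3ccccc3)[C@H]1CCC#C[Si](C)(C)C | intermediate (not isolated)
15 | (−)-8-phenylmenthyl 3-oxo-14-(trimethylsilyl)-15,16-dinorlabd-8(17)-en-13-yn-19-oate (5α-H, 10β-methyl, 4β-ester, 9β side chain) | C=C1CC[C@@H]2[C@](C)(CCC(=O)[C@]2(C)C(=O)O[C@@H]3C[C@H](C)CC[C@H]3C(C)(C)c3ccccc3)[C@H]1CCC#C[Si](C)(C)C | intermediate
16 | 14-(trimethylsilyl)-15,16-dinorlabd-8(17)-en-13-yne-3β,19-diol | C=C1CC[C@@H]2[C@](C)(CC[C@H](O)[C@]2(C)CO)[C@H]1CCC#C[Si](C)(C)C | intermediate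
17 | cyclic 3β,19-thionocarbonate of 16 | C=C1CC[C@@H]2[C@](C)(CC[C@@H]3OC(=S)OC[C@]23C)[C@H]1CCC#C[Si](C)(C)C | intermediate
18 | S-(tributylstannyl) O-[14-(trimethylsilyl)-15,16-dinorlabd-8(17)-en-13-yn-19-yl] thiocarbonate | C=C1CC[C@@H]2[C@](C)(CCC[C@]2(C)COC(=O)S[Sn](CCCC)(CCCC)CCCC)[C@H]1CCC#C[Si](C)(C)C | intermediate (not isolated)
19 | 15,16-dinorlabd-8(17)-en-13-yn-19-ol | C=C1CC[C@@H]2[C@](C)(CCC[C@]2(C)CO)[C@H]1CCC#C | intermediate
20 | 15,16-dinorlabd-8(17)-en-13-yn-19-oic acid | C=C1CC[C@@H]2[C@](C)(CCC[C@]2(C)C(=O)O)[C@H]1CCC#C | intermediate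
21 | methyl 15,16-dinorlabd-8(17)-en-13-yn-19-oate | C=C1CC[C@@H]2[C@](C)(CCC[C@]2(C)C(=O)OC)[C@H]1CCC#C | intermediate
22 | methyl 7α-hydroxy-15,16-dinorlabd-8(17)-en-13-yn-19-oate | C=C1[C@H](O)C[C@@H]2[C@](C)(CCC[C@]2(C)C(=O)OC)[C@H]1CCC#C | intermediate
23 | (13E)-alkenyl(dimethyl)alane of 22, C7 oxygen as dimethylaluminium alkoxide | C=C1[C@H](O[Al](C)C)C[C@@H]2[C@](C)(CCC[C@]2(C)C(=O)OC)[C@H]1CC/C(C)=C/[Al](C)C | intermediate (not isolated)
24 | methyl 7α,15-dihydroxylabda-8(17),13E-dien-19-oate | C=C1[C@H](O)C[C@@H]2[C@](C)(CCC[C@]2(C)C(=O)OC)[C@H]1CC/C(C)=C/CO | intermediate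
25 | methyl 15-(tert-butyldimethylsilyloxy)-7α-hydroxylabda-8(17),13E-dien-19-oate | C=C1[C@H](O)C[C@@H]2[C@](C)(CCC[C@]2(C)C(=O)OC)[C@H]1CC/C(C)=C/CO[Si](C)(C)C(C)(C)C | intermediate
26 | methyl 7β-acetoxy-15-(tert-butyldimethylsilyloxy)labda-8(17),13E-dien-19-oate | C=C1[C@@H](OC(C)=O)C[C@@H]2[C@](C)(CCC[C@]2(C)C(=O)OC)[C@H]1CC/C(C)=C/CO[Si](C)(C)C(C)(C)C | intermediate
27 | methyl 7β-acetoxy-15-hydroxylabda-8(17),13E-dien-19-oate | C=C1[C@@H](OC(C)=O)C[C@@H]2[C@](C)(CCC[C@]2(C)C(=O)OC)[C@H]1CC/C(C)=C/CO | target

## Step count and risks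

Total step count: 16. Longest linear sequence: 15 steps (steps 2 to 16, from geranyl bromide 4 and silylpropyne 5); step 1 is a one-step side branch.

Steps most likely to fail:

1. Step 6. What may go wrong is poor facial discrimination by the auxiliary when the C4 radical is not held in a chelate, together with loss of regiocontrol in the copper-mediated hydrogen loss (endocyclic alkene isomers). The fallback sets out from bromide 9 and (+)-8-phenylmenthol F8 (the enantiomer of 1) and separates ring formation from the setting of C4. Alcohol F8 is heated with 2,2,6-trimethyl-4H-1,3-dioxin-4-one (xylene, 140 °C) to give (+)-8-phenylmenthyl 3-oxobutanoate F1. Its dianion (NaH, then n-BuLi, THF, 0 °C) is alkylated with 9 to give the C2-unsubstituted keto ester F2. F2 is cyclized with Mn(OAc)3·2H2O and Cu(OAc)2·H2O in CF3CH2OH at 0 °C in the presence of Yb(OTf)3, conditions under which the radical reacts as a lanthanide chelate and strong auxiliary control has precedent, to give the C4-unmethylated bicyclic keto ester F3; this chelated, unmethylated radical is expected to cyclize with the opposite sense of induction to radical 12, hence the (+)-auxiliary. C-Methylation of the β-keto ester enolate of F3 (K2CO3, MeI, acetone) should occur from the α face, anti to the C10 methyl, placing the ester axial to give F9, the (+)-8-phenylmenthyl analogue of 15, and the route is rejoined at compound 16 by LiAlH4 reduction as in step 7.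

2. Step 15. What may go wrong is elimination of the activated axial allylic alcohol to a conjugated diene, or allylic capture of acetate at C17 instead of direct inversion at C7. The fallback sets out from compound 25 and replaces displacement by an oxidation–reduction sequence. Dess–Martin periodinane (CH2Cl2, NaHCO3) gives the exocyclic enone, methyl 15-(tert-butyldimethylsilyloxy)-7-oxolabda-8(17),13E-dien-19-oate F4. Luche reduction (NaBH4, CeCl3·7H2O, MeOH, −78 °C) should deliver hydride axially from the unhindered α face to give the equatorial alcohol, methyl 15-(tert-butyldimethylsilyloxy)-7β-hydroxylabda-8(17),13E-dien-19-oate F5. Acetylation (Ac2O, DMAP, pyridine) rejoins the route at compound 26.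

3. Step 13. What may go wrong is attack of the aluminium or lithium reagents on the ester, or incomplete hydroxymethylation of an alanate that also carries an aluminium alkoxide. The fallback sets out from compound 22 and builds the alkene by olefination instead of carbometalation. Ph3PAuCl/AgOTf-catalysed Markovnikov hydration of the terminal alkyne (aqueous dioxane, 60 °C) gives the methyl ketone, methyl 7α-hydroxy-13-oxo-14,15-dinorlabd-8(17)-en-19-oate F6. Horner–Wadsworth–Emmons olefination (triethyl phosphonoacetate, NaH, THF) gives the E-enoate, 15-ethyl 19-methyl 7α-hydroxylabda-8(17),13E-diene-15,19-dioate F7, with the minor Z isomer removed by chromatography. DIBAL-H (CH2Cl2, −78 °C) should reduce the conjugated ethyl ester in preference to the hindered axial C19 methyl ester and rejoin the route at compound 24.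

## Further compounds

F1 | step 6 | (+)-8-phenylmenthyl 3-oxobutanoate | CC(=O)CC(=O)O[C@H]1C[C@@H](C)CC[C@@H]1C(C)(C)c1ccccc1
F2 | step 6 | (+)-8-phenylmenthyl (6E,10E)-6,10-dimethyl-3-oxo-15-(trimethylsilyl)pentadeca-6,10-dien-14-ynoate | O=C(CC(=O)O[C@H]1C[C@@H](C)CC[C@@H]1C(C)(C)c1ccccc1)CC/C(C)=C/CC/C(C)=C/CCC#C[Si](C)(C)C
F3 | step 6 | C4-unmethylated analogue of F9 (ester drawn equatorial; C4 epimerisable) | C=C1CC[C@@H]2[C@](C)(CCC(=O)[C@H]2C(=O)O[C@H]3C[C@@H](C)CC[C@@H]3C(C)(C)c3ccccc3)[C@H]1CCC#C[Si](C)(C)C
F4 | step 15 | methyl 15-(tert-butyldimethylsilyloxy)-7-oxolabda-8(17),13E-dien-19-oate | C=C1C(=O)C[C@@H]2[C@](C)(CCC[C@]2(C)C(=O)OC)[C@H]1CC/C(C)=C/CO[Si](C)(C)C(C)(C)C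
F5 | step 15 | methyl 15-(tert-butyldimethylsilyloxy)-7β-hydroxylabda-8(17),13E-dien-19-oate | C=C1[C@@H](O)C[C@@H]2[C@](C)(CCC[C@]2(C)C(=O)OC)[C@H]1CC/C(C)=C/CO[Si](C)(C)C(C)(C)C
F6 | step 13 | methyl 7α-hydroxy-13-oxo-14,15-dinorlabd-8(17)-en-19-oate | C=C1[C@H](O)C[C@@H]2[C@](C)(CCC[C@]2(C)C(=O)OC)[C@H]1CCC(C)=O
F7 | step 13 | 15-ethyl 19-methyl 7α-hydroxylabda-8(17),13E-diene-15,19-dioate | C=C1[C@H](O)C[C@@H]2[C@](C)(CCC[C@]2(C)C(=O)OC)[C@H]1CC/C(C)=C/C(=O)OCC
F8 | step 6 | (+)-8-phenylmenthol, (1S,2R,5S)-5-methyl-2-(2-phenylpropan-2-yl)cyclohexan-1-ol | O[C@H]1C[C@@H](C)CC[C@@H]1C(C)(C)c1ccccc1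
F9 | step 6 | (+)-8-phenylmenthyl 3-oxo-14-(trimethylsilyl)-15,16-dinorlabd-8(17)-en-13-yn-19-oate | C=C1CC[C@@H]2[C@](C)(CCC(=O)[C@]2(C)C(=O)O[C@H]3C[C@@H](C)CC[C@@H]3C(C)(C)c3ccccc3)[C@H]1CCC#C[Si](C)(C)C
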